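**Retrosynthetic overview** (aromadendrane numbering for the terpene carbons; C7' is the benzylic carbon)
1. The oxepine ring (O, C2, C3, C4, C7' and the two aryl carbons) is opened back to a cis-fused chroman 10 (O, C3, C4, C7', two aryl carbons); the aryloxy group walks from C3 to C2, a 6→7 ring expansion.
2. Enabling feature: in 10 the oxygen sits on C3 of a C3–C2=C1 allyl unit and C10 still carries H. Ionisation and loss of H10 give the C10=C1–C2=C3 diene; protonation at C3 gives the C2–C1–C10 allyl cation, which the phenol (held on the β face by the C4–C7' bond) can reach only at C2.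
3. Chroman 10 comes from hemiketal 8 by α,β-dehydrogenation and hydride reduction; 8 is the hetero-Diels–Alder adduct of an o-quinone methide (from 4 + 5) with silyl enol ether 3, which sets quaternary C4 and C7'.
4. Enol ether 3 comes from (−)-α-gurjunene by allylic oxidation at C3 and copper-hydride conjugate reduction (sets H5); the cyclopropane and seven-membered carbocycle come from the chiral pool.
5. Ring order: carbocycles (chiral pool) → chroman (step 3) → oxepine (step 6).

Key step: step 6

Assumptions: (−)-α-gurjunene is taken as the (1aR,4R,4aR,7bS) isomer drawn in the list (1β-H, 10β-H, 6α-H, 7α-H), whose cyclopropane centres are those of the target. Hemiketal 8 and enone 9 are in ring–chain equilibrium; 8 is drawn closed and 9 open.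

Step 1
Reactants: 1 (−)-α-gurjunene
Product: 2 (1βH,10βH)-aromadendr-4-en-3-one (3-oxo-α-gurjunene)
Conditions: Rh2(cap)4 (1 mol %), t-BuOOH (5 equiv), K2CO3, CH2Cl2, rt
Reagents that add atoms: tert-butyl hydroperoxide, CC(C)(C)OO
Why: Dirhodium caprolactamate/TBHP allylic oxidation should convert the only allylic methylene of the tetrasubstituted C4=C5 alkene (C3) into the cyclopentenone carbonyl, with no new stereocentre.

Step 2
Reactants: 2 (1βH,10βH)-aromadendr-4-en-3-one
Product: 3 (1βH,5βH,10βH)-3-[dimethyl(phenyl)silyloxy]aromadendr-3-ene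
Conditions: [(Ph3P)CuH]6 (5 mol %), PhMe2SiH (1.5 equiv), toluene, rt
Reagents that add atoms: dimethylphenylsilane, C[SiH](C)c1ccccc1
Why: Copper-hydride 1,4-hydrosilylation (Stryker-type conjugate reduction) should deliver hydride to C5 from the convex β face (the seven-membered ring leaves C1 on the α side), setting H5 cis to H1, and trap the enolate in place as the regiodefined C3=C4 silyl enol ether.

Step 3
Reactants: 3 (1βH,5βH,10βH)-3-[dimethyl(phenyl)silyloxy]aromadendr-3-ene; 4 2,4,6-trihydroxybenzene-1,3-dicarbaldehyde; 5 3-methylbutanal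
Product: 8 cis-fused chroman hemiketal (ring O on C3β, 3α-OH, C7' on C4β, 4α-methyl, 7'R isobutyl, 1βH, 5βH), via o-quinone methide 6 (not isolated), via silyl ketal 7 (not isolated)
Conditions: EDDA (10 mol %), 4 Å MS, MeCN, 40 °C; then AcOH–THF–H2O, rt
Reagents that add atoms: none
Why: Domino Knoevenagel/inverse-demand hetero-Diels–Alder reaction: the E-configured o-quinone methide 6 should add to the electron-rich enol ether from the convex β face of the cis-fused hydroazulene with the silyloxy/methyl side endo, which sets quaternary C4 and C7' together (isobutyl cis to the C4 methyl), and the acidic work-up cleaves silyl ketal 7 to hemiketal 8.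

Step 4
Reactants: 8 cis-fused chroman hemiketal
Product: 9 4β-[(1R)-1-(3,5-diformyl-2,4,6-trihydroxyphenyl)-3-methylbutyl]-(5βH,10βH)-aromadendr-1-en-3-one
Conditions: Pd(TFA)2 (10 mol %), 4,5-diazafluoren-9-one (10 mol %), O2 (1 atm), DMSO, 60 °C
Reagents that add atoms: none
Why: Aerobic Pd(II) α,β-dehydrogenation of the ring-opened ketone: enolisation is possible only toward C2 (C4 is quaternary), and β-hydride elimination of H1 should give the C1=C2 enone without touching C5.

Step 5
Reactants: 9 4β-aryl(isobutyl)methyl-aromadendr-1-en-3-one (reacting as its cyclic hemiketal)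
Product: 10 cis-fused allyl aryl ether chroman (O on C3β, 3α-H, C2=C1 alkene, 10β-H, 5β-H, C7' on C4β)
Conditions: Et3SiH (3 equiv), TFA (5 equiv), CH2Cl2, −40 °C
Reagents that add atoms: none
Why: Ionic hydrogenation of a lactol (Kishi-type reduction): the hemiketal should ionise to the ring-retained, allyl-stabilised oxocarbenium ion and accept hydride at C3 from the open α face, giving the cis-fused chroman, while the hydrogen-bonded formyl groups are not ionised at this temperature.

Step 6
Reactants: 10 cis-fused allyl aryl ether chroman
Product: 12 CNP0388405.1 (target), via phenol-diene 11 (not isolated)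
Conditions: (PhO)2P(O)OH (10 mol %), HFIP–CH2Cl2 (1:4), 40 °C
Reagents that add atoms: none
Why: Proposed new method: protonation of the ether oxygen of 10 (the diformylphloroglucinol oxide is a carboxylate-like leaving group) ionises the allylic C3–O bond, the C3–C2–C1 allyl cation loses H10 to give phenol–diene 11, and reprotonation of the diene at its unhindered terminus C3 gives the C2–C1–C10 allyl cation, which the phenol captures at C2; the closest known reaction types are the acid-catalysed 1,4-addition of phenols to 1,3-dienes and the acid-induced ring-opening/reclosure isomerisation of chroman-type o-quinone methide adducts. The seven-membered ring closes by 7-exo attack of oxygen on the allyl terminus C2, with the π-system outside the new ring. C2 is the only new stereocentre and is fixed by the tether, because the phenol held on the β face by the C4–C7' bond can bridge C2 and C4 only cis; C4, C5, C6, C7 and C7' are not touched. The step needs loss of H10 rather than H5 from the first cation, protonation of 11 at C3 rather than C10, and capture at C2 rather than C10; H5 is shielded between quaternary C4 and the cyclopropane, protonation at C10 only returns to 10, and O–C10 closure would need a strained nine-membered ring. The step runs under thermodynamic control and should be driven by the tetrasubstituted ledene-type C1=C10 alkene.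

**Compound list**
1 | (−)-α-gurjunene | C[C@@H]1CC[C@@H]2[C@@H](C2(C)C)C2=C(C)CC[C@H]12 | starting material
2 | (1βH,10βH)-aromadendr-4-en-3-one | C[C@@H]1CC[C@@H]2[C@@H](C2(C)C)C2=C(C)C(=O)C[C@H]12 | intermediate
3 | (1βH,5βH,10βH)-3-[dimethyl(phenyl)silyloxy]aromadendr-3-ene | C[C@@H]1CC[C@@H]2[C@@H](C2(C)C)[C@@H]2C(C)=C(O[Si](C)(C)c3ccccc3)C[C@H]12 | intermediate
4 | 2,4,6-trihydroxybenzene-1,3-dicarbaldehyde | O=Cc1c(O)cc(O)c(C=O)c1O | starting material
5 | 3-methylbutanal | CC(C)CC=O | starting material
6 | o-quinone methide, 2,4-diformyl-3,5-dihydroxy-6-(3-methylbutylidene)cyclohexa-2,4-dienone | CC(C)CC=C1C(=O)C(C=O)=C(O)C(C=O)=C1O | intermediate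
7 | silyl ketal chroman (3α-OSiMe2Ph, ring O on C3β, C7' on C4β) | C[C@@H]1CC[C@@H]2[C@@H](C2(C)C)[C@@H]2[C@@]3(C)[C@H](CC(C)C)c4c(O)c(C=O)c(O)c(C=O)c4O[C@@]3(O[Si](C)(C)c5ccccc5)C[C@H]12 | intermediate
8 | cis-fused chroman hemiketal (3α-OH) | C[C@@H]1CC[C@@H]2[C@@H](C2(C)C)[C@@H]2[C@@]3(C)[C@H](CC(C)C)c4c(O)c(C=O)c(O)c(C=O)c4O[C@@]3(O)C[C@H]12 | intermediate
9 | 4β-[(1R)-1-(3,5-diformyl-2,4,6-trihydroxyphenyl)-3-methylbutyl]-(5βH,10βH)-aromadendr-1-en-3-one | C[C@@H]1CC[C@@H]2[C@@H](C2(C)C)[C@H]2C1=CC(=O)[C@]2(C)[C@H](CC(C)C)c1c(O)c(C=O)c(O)c(C=O)c1O | intermediate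
10 | cis-fused allyl aryl ether chroman (O on C3β, C1=C2, 10β-H) | C[C@@H]1CC[C@@H]2[C@@H](C2(C)C)[C@H]2C1=C[C@@H]1Oc3c(C=O)c(O)c(C=O)c(O)c3[C@@H](CC(C)C)[C@@]12C | intermediate
11 | phenol–diene, 4β-[(1S)-1-(3,5-diformyl-2,4,6-trihydroxyphenyl)-3-methylbutyl]aromadendra-1(10),2-diene | CC1=C2C=C[C@](C)([C@H](CC(C)C)c4c(O)c(C=O)c(O)c(C=O)c4O)[C@H]2[C@H]3[C@@H](CC1)C3(C)C | intermediate
12 | CNP0388405.1 | CC1=C2[C@H]([C@H]3[C@@H](CC1)C3(C)C)[C@]1(C)C[C@H]2Oc2c(C=O)c(O)c(C=O)c(O)c2[C@H]1CC(C)C | target

**Total step count:** 6. **Longest linear sequence:** 6 steps (from 1).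

**Steps most likely to fail**

1. Step 6 (Proposed new method). The acid relay may remove H5 instead of H10 from the first allyl cation, which would scramble C5 or lead to the C1=C5 isomer. It may also open the cyclopropane through a cation at C5, or stop at the six-membered ring if the equilibrium does not favour the oxepine. Fallback, setting out from 10: excess KOt-Bu in THF at 0 °C to rt should effect the known base-mediated 1,4-elimination of the allylic aryl ether, where the bulky base takes the peripheral H10, and phenol–diene 11 is isolated. Pd(PPh3)4 (5 mol %) in THF at rt should then add the acidic phenol O–H across the 1,3-diene (hydropalladation at C3, C–O bond formation at C2 of the π-allyl), which comes back to the route at 12.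

2. Step 5. Hydride may be delivered to C1 instead of C3, giving an enol ether that is then over-reduced, or the product allyl ether may ionise again and be cleaved reductively. Fallback, setting out from 9: Luche reduction (NaBH4, CeCl3·7H2O, MeOH, −78 °C; the formyl groups are deactivated as phenolate-conjugated, in situ acetalised carbonyls) should give the allylic alcohol F1. Catalytic PPTS in CH2Cl2 at 0 °C should then close the ether at the proximal allyl terminus C3 (SN1-type cycloetherification), which comes back to the route at 10.

3. Step 4. The ketone is masked as a hemiketal, so dehydrogenation may be slow, and the Pd(II)/O2 system may over-oxidise (γ,δ-dehydrogenation toward C10, or oxidation of the phenols). Fallback, setting out from 8: PhSeCl in EtOAc at rt should selenenylate the only enolisable position (C2) to give the α-phenylseleno ketone F2. NaIO4 in aqueous THF at rt should then oxidise it to the selenoxide, whose syn elimination toward H1 comes back to the route at 9.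

**Further compounds**
F0 | step 6 | none | none
F1 | step 5 | 4β-[(1S)-1-(3,5-diformyl-2,4,6-trihydroxyphenyl)-3-methylbutyl]-(5βH,10βH)-aromadendr-1-en-3-ol (either C3 epimer) | C[C@@H]1CC[C@@H]2[C@@H](C2(C)C)[C@H]2C1=CC(O)[C@]2(C)[C@H](CC(C)C)c1c(O)c(C=O)c(O)c(C=O)c1O
F2 | step 4 | 2-phenylseleno-4β-[(1R)-1-(3,5-diformyl-2,4,6-trihydroxyphenyl)-3-methylbutyl]-(1βH,5βH,10βH)-aromadendran-3-one | C[C@@H]1CC[C@@H]2[C@@H](C2(C)C)[C@H]2[C@@H]1C([Se]c1ccccc1)C(=O)[C@]2(C)[C@H](CC(C)C)c1c(O)c(C=O)c(O)c(C=O)c1O
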